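**Retrosynthetic overview**

- Feature used: C3' of the norbornane ring, the carbon that ends as CMe2, is bonded directly to the spiro carbon C2' shared with the pyran ring. Carried as a ketone, C3' makes C2' enolisable (for exo bromination), activates C2' for substitution, and is turned into CMe2 at the end.
- Key disconnection O1–C2': the pyran ring is closed by intramolecular phenoxide displacement of the exo tertiary bromide of α-bromoketone 22 with inversion, giving O1 endo and C3 exo in 23.
- 22 comes from exo alkylation of the enolate of (1S,4R)-norcamphor 16 with iodide 15 (C2'–C3 bond), then hydrogenation, silyl enol ether formation and exo bromination.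
- 15 comes from an Evans alkylation that sets C4, on an arylacetic acid made from 3,5-dimethoxyphenol by Claisen rearrangement.
- Ring order: the benzene and norbornane rings are bought; the pyran ring is the only ring formed (step 13). Endgame: C=O → C=CH2 → cyclopropane → CMe2, Rieche diformylation, demethylation.

Key step: step 13

Remark: chroman atoms are unprimed, norbornane atoms primed. (1S,4R)-Norcamphor is taken as available enantiopure. Compounds 18 and 19 are drawn as the 3-exo epimers, but C3 is planarised in step 11, so its configuration at that stage is immaterial.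

**Route**

Step 1
Reactants: 1 3,5-dimethoxyphenol; 2 allyl bromide
Product: 3 1-(allyloxy)-3,5-dimethoxybenzene
Conditions: K2CO3, acetone, reflux
Reagents that add atoms: none
Why: Williamson O-allylation of the phenoxide with a reactive allylic bromide should proceed cleanly; no stereocentre is involved.

Step 2
Reactants: 3 1-(allyloxy)-3,5-dimethoxybenzene
Product: 4 2-allyl-3,5-dimethoxyphenol
Conditions: N,N-diethylaniline, 190–200 °C, sealed tube
Reagents that add atoms: none
Why: Thermal aromatic Claisen rearrangement ([3,3] shift, then tautomerisation); the two ortho positions are equivalent by symmetry, so one regioisomer should form and the 2-hydroxy-4,6-dimethoxy pattern is fixed without ambiguity.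

Step 3
Reactants: 4 2-allyl-3,5-dimethoxyphenol
Product: 5 2-allyl-1-(benzyloxy)-3,5-dimethoxybenzene
Conditions: BnBr, K2CO3, DMF, rt
Reagents that add atoms: benzyl bromide BrCc1ccccc1
Why: Williamson benzylation; the benzyl ether tolerates oxidants, enolates and hydride up to step 10, where it is removed together with the alkene reduction.

Step 4
Reactants: 5 2-allyl-1-(benzyloxy)-3,5-dimethoxybenzene
Product: 8 [2-(benzyloxy)-4,6-dimethoxyphenyl]acetic acid, via vicinal diol 6 (not isolated), via arylacetaldehyde 7 (not isolated)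
Conditions: OsO4 (cat.), NaIO4, 2,6-lutidine, dioxane/H2O, rt; then NaClO2, NaH2PO4, 2-methyl-2-butene, t-BuOH/H2O, 0 °C → rt
Reagents that add atoms: osmium tetroxide O=[Os](=O)(=O)=O; sodium periodate [Na+].[O-]I(=O)(=O)=O; sodium chlorite [Na+].[O-]Cl=O
Why: Lemieux–Johnson cleavage of the terminal alkene followed by Pinnick oxidation of the crude aldehyde; buffered, non-acidic conditions and the HOCl scavenger should spare the electron-rich ring and the benzyl ether.

Step 5
Reactants: 8 [2-(benzyloxy)-4,6-dimethoxyphenyl]acetic acid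
Product: 10 (4R)-4-benzyl-3-{[2-(benzyloxy)-4,6-dimethoxyphenyl]acetyl}-1,3-oxazolidin-2-one, via mixed pivalic anhydride 9 (not isolated)
Conditions: PivCl, Et3N, THF, −20 °C; then (R)-4-benzyl-2-oxazolidinone, LiCl, −20 °C → rt
Reagents that add atoms: pivaloyl chloride CC(C)(C)C(Cl)=O (its atoms remain only in 9); (R)-4-benzyl-1,3-oxazolidin-2-one O=C1N[C@H](Cc2ccccc2)CO1
Why: N-acylation of the oxazolidinone through the mixed anhydride (LiCl/Et3N protocol); the hindered pivaloyl carbonyl directs attack to the arylacetyl carbonyl.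

Step 6
Reactants: 10 (4R)-4-benzyl-3-{[2-(benzyloxy)-4,6-dimethoxyphenyl]acetyl}-1,3-oxazolidin-2-one; 11 methallyl bromide
Product: 13 (4R)-4-benzyl-3-{(2R)-2-[2-(benzyloxy)-4,6-dimethoxyphenyl]-4-methylpent-4-enoyl}-1,3-oxazolidin-2-one, via sodium Z-enolate 12 (not isolated)
Conditions: NaN(SiMe3)2 (1.05 equiv), THF, −78 °C; then 11, −78 → −40 °C; AcOH quench
Reagents that add atoms: none
Why: Evans asymmetric alkylation: the chelated Z-enolate is attacked by the allylic bromide on the face opposite the C4 benzyl group of the (R)-auxiliary, which should set the benzylic centre (later C4) as 2R; the reactive methallyl halide stands in for the sluggish isobutyl iodide and is saturated in step 10.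

Step 7
Reactants: 13 (4R)-4-benzyl-3-{(2R)-2-[2-(benzyloxy)-4,6-dimethoxyphenyl]-4-methylpent-4-enoyl}-1,3-oxazolidin-2-one
Product: 14 (2R)-2-[2-(benzyloxy)-4,6-dimethoxyphenyl]-4-methylpent-4-en-1-ol
Conditions: LiBH4, MeOH (1 equiv), THF, 0 °C
Reagents that add atoms: none
Why: Reductive cleavage of the imide with LiBH4 at 0 °C is fast and non-basic enough that the α-aryl centre should not epimerise; the alkene and benzyl ether are inert and the auxiliary is recovered.

Step 8
Reactants: 14 (2R)-2-[2-(benzyloxy)-4,6-dimethoxyphenyl]-4-methylpent-4-en-1-ol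
Product: 15 1-(benzyloxy)-2-[(2R)-1-iodo-4-methylpent-4-en-2-yl]-3,5-dimethoxybenzene
Conditions: I2, PPh3, imidazole, CH2Cl2, 0 °C → rt
Reagents that add atoms: iodine II
Why: Appel-type (Garegg–Samuelsson) iodination by SN2 at the primary carbon, leaving the adjacent stereocentre untouched; the iodide is used at once and kept cold.

Step 9
Reactants: 16 (1S,4R)-norcamphor; 15 1-(benzyloxy)-2-[(2R)-1-iodo-4-methylpent-4-en-2-yl]-3,5-dimethoxybenzene
Product: 18 (1S,3S,4R)-3-exo-{(2R)-2-[2-(benzyloxy)-4,6-dimethoxyphenyl]-4-methylpent-4-en-1-yl}bicyclo[2.2.1]heptan-2-one, via lithium enolate 17 (not isolated)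
Conditions: LiN(iPr)2, THF, −78 °C (16 in twofold excess); then 15, DMPU, −78 → 0 °C
Reagents that add atoms: none
Why: SN2 alkylation of the lithium enolate, which can only form toward C3 because the other α-carbon is a bridgehead; attack on the exo face should place the side chain exo, and excess enolate with DMPU favours substitution over dehydroiodination.

Step 10
Reactants: 18 (1S,3S,4R)-3-exo-{(2R)-2-[2-(benzyloxy)-4,6-dimethoxyphenyl]-4-methylpent-4-en-1-yl}bicyclo[2.2.1]heptan-2-one
Product: 19 (1S,3S,4R)-3-exo-[(2S)-2-(2-hydroxy-4,6-dimethoxyphenyl)-4-methylpentyl]bicyclo[2.2.1]heptan-2-one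
Conditions: H2 (1 atm), Pd/C, EtOAc/EtOH, rt
Reagents that add atoms: none
Why: One heterogeneous hydrogenation should saturate the 1,1-disubstituted alkene to the isobutyl group and hydrogenolyse the benzyl ether, while the hindered ketone is not reduced over palladium at this pressure.

Step 11
Reactants: 19 (1S,3S,4R)-3-exo-[(2S)-2-(2-hydroxy-4,6-dimethoxyphenyl)-4-methylpentyl]bicyclo[2.2.1]heptan-2-one
Product: 20 bis(trimethylsilyl) derivative of 19 (2-trimethylsilyloxy-norborn-2-ene with the side chain on C3, aryl O–SiMe3)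
Conditions: Me3SiOTf, Et3N, CH2Cl2, 0 °C → rt; non-aqueous work-up
Reagents that add atoms: trimethylsilyl trifluoromethanesulfonate C[Si](C)(C)OS(=O)(=O)C(F)(F)F
Why: Soft enolisation and silylation; only one enol regiochemistry exists (bridgehead on the other side), both C3 epimers converge, and the phenol is masked in the same operation.

Step 12
Reactants: 20 bis(trimethylsilyl) derivative of 19
Product: 22 (1S,3S,4R)-3-exo-bromo-3-[(2S)-2-(2-hydroxy-4,6-dimethoxyphenyl)-4-methylpentyl]bicyclo[2.2.1]heptan-2-one, via aryl silyl ether bromoketone 21 (not isolated)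
Conditions: NBS (1.0 equiv), THF, −78 °C; then 1 M HCl, THF, 0 °C
Reagents that add atoms: N-bromosuccinimide BrN1C(=O)CCC1=O
Why: Electrophilic bromination of the silyl enol ether on the open exo face of the norbornene should put bromine exo and the side chain endo at the future C2'; at −78 °C with one equivalent the enol ether should outcompete the trioxygenated arene, and the acidic work-up frees the phenol.

Step 13
Reactants: 22 (1S,3S,4R)-3-exo-bromo-3-[(2S)-2-(2-hydroxy-4,6-dimethoxyphenyl)-4-methylpentyl]bicyclo[2.2.1]heptan-2-one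
Product: 23 (1'R,2R,4S,4'S)-4-isobutyl-5,7-dimethoxyspiro[chromane-2,2'-bicyclo[2.2.1]heptan]-3'-one (O1 endo, C3 exo)
Conditions: Cs2CO3 (1.5 equiv), degassed DMF, 0 °C → rt
Reagents that add atoms: none
Why: Cs2CO3 deprotonates the phenol and the cesium phenoxide displaces the exo tertiary bromide α to the ketone from the endo face in an intramolecular SN2 reaction that forms O1–C2 and closes the pyran ring in the 6-exo-tet mode. The closest known reaction type is the Williamson-type O-alkylation of phenoxides by tertiary α-bromo ketones and esters (aryloxyisobutyrate synthesis), where the adjacent carbonyl lowers the barrier to backside attack at the tertiary carbon. The stereocentre concerned, C2', is controlled by inversion of the exo C–Br bond set in step 12, so O1 should end endo and C3 exo as in the target, while C4, C1' and C4' are untouched. The step needs substitution to win over loss of HBr and over ionisation: elimination toward bridgehead C1' or toward the carbonyl is impossible, the only α'-hydrogen is at bridgehead C4' so no Favorskii path exists, and a weakly basic phenoxide in a dipolar aprotic solvent without Lewis acid disfavours both E2 toward the side-chain CH2 and formation of an α-keto cation. Degassing protects the electron-rich phenoxide, and the tether makes the closure fast enough that no high dilution should be needed.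

Step 14
Reactants: 23 (1'R,2R,4S,4'S)-4-isobutyl-5,7-dimethoxyspiro[chromane-2,2'-bicyclo[2.2.1]heptan]-3'-one
Product: 24 (1'R,2R,4S,4'S)-4-isobutyl-5,7-dimethoxy-3'-methylenespiro[chromane-2,2'-bicyclo[2.2.1]heptane]
Conditions: Cp2TiMe2 (3 equiv), toluene, 75 °C, dark
Reagents that add atoms: dimethyltitanocene C[Ti](C)(C1C=CC=C1)C1C=CC=C1
Why: Petasis methylenation suits a hindered, non-enolisable ketone flanked by a quaternary carbon and a bridgehead, and its non-basic conditions leave the aryl ethers alone.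

Step 15
Reactants: 24 (1'R,2R,4S,4'S)-4-isobutyl-5,7-dimethoxy-3'-methylenespiro[chromane-2,2'-bicyclo[2.2.1]heptane]
Product: 25 3'-spirocyclopropane analogue of 24 (cyclopropane spiro-fused at C3')
Conditions: Et2Zn, CH2I2, CH2Cl2, 0 °C → rt
Reagents that add atoms: diiodomethane ICI
Why: Simmons–Smith cyclopropanation (Furukawa variant) of the exocyclic 1,1-disubstituted alkene, assisted by the allylic ether oxygen O1; no new stereocentre arises because the two new CH2 groups are equivalent.

Step 16
Reactants: 25 3'-spirocyclopropane analogue of 24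
Product: 26 (1'R,2R,4S,4'S)-4-isobutyl-5,7-dimethoxy-3',3'-dimethylspiro[chromane-2,2'-bicyclo[2.2.1]heptane]
Conditions: H2 (3 atm), PtO2, AcOH, rt
Reagents that add atoms: none
Why: Catalytic hydrogenolysis of the cyclopropane at its least hindered CH2–CH2 bond should deliver the gem-dimethyl group; the arene and the alkyl aryl ether are not reduced at this pressure.

Step 17
Reactants: 26 (1'R,2R,4S,4'S)-4-isobutyl-5,7-dimethoxy-3',3'-dimethylspiro[chromane-2,2'-bicyclo[2.2.1]heptane]
Product: 27 (1'R,2R,4S,4'S)-4-isobutyl-5,7-dimethoxy-3',3'-dimethylspiro[chromane-2,2'-bicyclo[2.2.1]heptane]-6,8-dicarbaldehyde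
Conditions: Cl2CHOMe (excess), TiCl4, CH2Cl2, −78 → 0 °C; then ice-water
Reagents that add atoms: dichloromethyl methyl ether COC(Cl)Cl; water O
Why: Twofold Rieche formylation at C6 and C8, the only free ring positions, each flanked by two oxygen substituents; low temperature should spare the tertiary alkyl aryl ether from ionisation.

Step 18
Reactants: 27 (1'R,2R,4S,4'S)-4-isobutyl-5,7-dimethoxy-3',3'-dimethylspiro[chromane-2,2'-bicyclo[2.2.1]heptane]-6,8-dicarbaldehyde
Product: 28 (1'R,2R,4S,4'S)-5,7-dihydroxy-4-isobutyl-3',3'-dimethylspiro[chromane-2,2'-bicyclo[2.2.1]heptane]-6,8-dicarbaldehyde (target)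
Conditions: NaSEt (excess), DMF, 100 °C; then 1 M HCl
Reagents that add atoms: none
Why: Nucleophilic demethylation by SN2 attack of thiolate on the two O-methyl groups, each made a good leaving phenoxide by an ortho formyl group; without acid or Lewis acid the tertiary O1–C2 ether, which cannot undergo SN2, should stay intact.

**Compound list**

1 | 3,5-dimethoxyphenol | COc1cc(O)cc(OC)c1 | starting material
2 | allyl bromide | C=CCBr | starting material
3 | 1-(allyloxy)-3,5-dimethoxybenzene | C=CCOc1cc(OC)cc(OC)c1 | intermediate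
4 | 2-allyl-3,5-dimethoxyphenol | C=CCc1c(O)cc(OC)cc1OC | intermediate
5 | 2-allyl-1-(benzyloxy)-3,5-dimethoxybenzene | C=CCc1c(OCc2ccccc2)cc(OC)cc1OC | intermediate
6 | 3-[2-(benzyloxy)-4,6-dimethoxyphenyl]propane-1,2-diol (racemic, not isolated) | OCC(O)Cc1c(OCc2ccccc2)cc(OC)cc1OC | intermediate
7 | [2-(benzyloxy)-4,6-dimethoxyphenyl]acetaldehyde (not isolated) | O=CCc1c(OCc2ccccc2)cc(OC)cc1OC | intermediate
8 | [2-(benzyloxy)-4,6-dimethoxyphenyl]acetic acid | OC(=O)Cc1c(OCc2ccccc2)cc(OC)cc1OC | intermediate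
9 | [2-(benzyloxy)-4,6-dimethoxyphenyl]acetic pivalic anhydride (not isolated) | CC(C)(C)C(=O)OC(=O)Cc1c(OCc2ccccc2)cc(OC)cc1OC | intermediate
10 | (4R)-4-benzyl-3-{[2-(benzyloxy)-4,6-dimethoxyphenyl]acetyl}-1,3-oxazolidin-2-one | O=C(Cc1c(OCc2ccccc2)cc(OC)cc1OC)N1[C@H](Cc2ccccc2)COC1=O | intermediate
11 | methallyl bromide (3-bromo-2-methylprop-1-ene) | CC(=C)CBr | starting material
12 | sodium Z-enolate of 10 (not isolated) | [Na+].[O-]/C(=C\c1c(OCc2ccccc2)cc(OC)cc1OC)N1[C@H](Cc2ccccc2)COC1=O | intermediate
13 | (4R)-4-benzyl-3-{(2R)-2-[2-(benzyloxy)-4,6-dimethoxyphenyl]-4-methylpent-4-enoyl}-1,3-oxazolidin-2-one | CC(=C)C[C@@H](C(=O)N1[C@H](Cc2ccccc2)COC1=O)c1c(OCc2ccccc2)cc(OC)cc1OC | intermediate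
14 | (2R)-2-[2-(benzyloxy)-4,6-dimethoxyphenyl]-4-methylpent-4-en-1-ol | CC(=C)C[C@@H](CO)c1c(OCc2ccccc2)cc(OC)cc1OC | intermediate
15 | 1-(benzyloxy)-2-[(2R)-1-iodo-4-methylpent-4-en-2-yl]-3,5-dimethoxybenzene | CC(=C)C[C@@H](CI)c1c(OCc2ccccc2)cc(OC)cc1OC | intermediate
16 | (1S,4R)-norcamphor | C1[C@@H]2CC[C@@H](C2)C1=O | starting material
17 | lithium enolate of (1S,4R)-norcamphor (not isolated) | [Li+].[O-]C1=C[C@@H]2CC[C@H]1C2 | intermediate
18 | (1S,3S,4R)-3-exo-{(2R)-2-[2-(benzyloxy)-4,6-dimethoxyphenyl]-4-methylpent-4-en-1-yl}bicyclo[2.2.1]heptan-2-one | CC(=C)C[C@@H](C[C@H]1[C@@H]2CC[C@@H](C2)C1=O)c1c(OCc2ccccc2)cc(OC)cc1OC | intermediate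
19 | (1S,3S,4R)-3-exo-[(2S)-2-(2-hydroxy-4,6-dimethoxyphenyl)-4-methylpentyl]bicyclo[2.2.1]heptan-2-one | CC(C)C[C@@H](C[C@H]1[C@@H]2CC[C@@H](C2)C1=O)c1c(O)cc(OC)cc1OC | intermediate
20 | bis(trimethylsilyl) derivative of 19 (silyl enol ether and aryl silyl ether) | CC(C)C[C@@H](CC1=C(O[Si](C)(C)C)[C@H]2CC[C@@H]1C2)c1c(O[Si](C)(C)C)cc(OC)cc1OC | intermediate
21 | (1S,3S,4R)-3-exo-bromo-3-{(2S)-2-[4,6-dimethoxy-2-(trimethylsilyloxy)phenyl]-4-methylpentyl}bicyclo[2.2.1]heptan-2-one (not isolated) | CC(C)C[C@@H](C[C@]1(Br)[C@@H]2CC[C@@H](C2)C1=O)c1c(O[Si](C)(C)C)cc(OC)cc1OC | intermediate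
22 | (1S,3S,4R)-3-exo-bromo-3-[(2S)-2-(2-hydroxy-4,6-dimethoxyphenyl)-4-methylpentyl]bicyclo[2.2.1]heptan-2-one | CC(C)C[C@@H](C[C@]1(Br)[C@@H]2CC[C@@H](C2)C1=O)c1c(O)cc(OC)cc1OC | intermediate
23 | (1'R,2R,4S,4'S)-4-isobutyl-5,7-dimethoxyspiro[chromane-2,2'-bicyclo[2.2.1]heptan]-3'-one | CC(C)C[C@H]1C[C@@]2(Oc3cc(OC)cc(OC)c31)[C@@H]1CC[C@@H](C1)C2=O | intermediate
24 | (1'R,2R,4S,4'S)-4-isobutyl-5,7-dimethoxy-3'-methylenespiro[chromane-2,2'-bicyclo[2.2.1]heptane] | CC(C)C[C@H]1C[C@@]2(Oc3cc(OC)cc(OC)c31)[C@@H]1CC[C@@H](C1)C2=C | intermediate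
25 | 3'-spirocyclopropane analogue of 24 | CC(C)C[C@H]1C[C@@]2(Oc3cc(OC)cc(OC)c31)[C@@H]1CC[C@@H](C1)C21CC1 | intermediate
26 | (1'R,2R,4S,4'S)-4-isobutyl-5,7-dimethoxy-3',3'-dimethylspiro[chromane-2,2'-bicyclo[2.2.1]heptane] | CC(C)C[C@H]1C[C@@]2(Oc3cc(OC)cc(OC)c31)[C@@H]1CC[C@@H](C1)C2(C)C | intermediate
27 | (1'R,2R,4S,4'S)-4-isobutyl-5,7-dimethoxy-3',3'-dimethylspiro[chromane-2,2'-bicyclo[2.2.1]heptane]-6,8-dicarbaldehyde | CC(C)C[C@H]1C[C@@]2(Oc3c(C=O)c(OC)c(C=O)c(OC)c31)[C@@H]1CC[C@@H](C1)C2(C)C | intermediate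
28 | (1'R,2R,4S,4'S)-5,7-dihydroxy-4-isobutyl-3',3'-dimethylspiro[chromane-2,2'-bicyclo[2.2.1]heptane]-6,8-dicarbaldehyde | CC(C)C[C@H]1C[C@@]2(Oc3c(C=O)c(O)c(C=O)c(O)c31)[C@@H]1CC[C@@H](C1)C2(C)C | target

**Step count**

Total: 18 steps. Longest linear sequence: 18 steps (1 → 28); norcamphor 16 enters at step 9.

**Steps most likely to fail**

Step 13 (key ring closure). Dehydrobromination toward the side-chain CH2, whose hydrogens the tethered phenoxide can reach, may outrun substitution and be followed by 5-exo oxa-Michael closure to a dihydrobenzofuran. Alternatively the hindered endo trajectory may simply stop the displacement. The fallback closes the same ring through C2'–C3 instead of O1–C2; it sets out from 14 (with 16) and comes back at 23. Alcohol 14 would be silylated (t-BuMe2SiCl, imidazole) to the silyl ether F1 and hydrogenated (H2, Pd/C) to the phenol F2. Separately, 16 would be formylated (HCO2Et, NaH) to the hydroxymethylene ketone F3 and converted by deformylative diazo transfer (4-acetamidobenzenesulfonyl azide, Et3N) into 3-diazonorcamphor F4. O–H insertion of F4 into F2 catalysed by Rh2(OAc)4 would give the α-aryloxy ketone F5 as a mixture of C3 epimers, both usable. Bu4NF would free the primary alcohol F6, and I2/PPh3/imidazole would give the iodide F7. KN(SiMe3)2 in THF would then form the α-aryloxy enolate, whose intramolecular C-alkylation on the exo face (6-exo-tet) places C3 exo and leaves O1 endo, which is 23.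

Step 9 (enolate alkylation). Substitution at the β-branched primary iodide may be slow enough for dehydroiodination by the enolate to compete. Displacement of iodide by the neighbouring benzyloxy oxygen, with loss of the benzyl group, may compete as well. The fallback forms the same C–C bond by aldol condensation; it sets out from 14 (with 16) and comes back at 19. Buffered Dess–Martin oxidation of 14 would give the aldehyde F8, used at once and cold to limit epimerisation of its α-aryl centre. Addition of enolate 17 at −78 °C would give the aldol adduct F9, and mesylation followed by DBU elimination would give the enone F10. Hydrogenation over Pd/C would saturate both alkenes and cleave the benzyl ether to give 19; the C3 configuration is again irrelevant.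

Step 18 (demethylation). The second ether cleavage may stall once the first phenoxide deactivates the ring, or thiolate may attack a ring carbon or a formyl group instead of the methyl groups. The fallback reverses the order of the last two operations; it sets out from 26 and comes back at 28. BBr3 in CH2Cl2 (−78 → 0 °C) would cleave both methyl ethers of 26 to the diol F11. Rieche formylation of F11 (Cl2CHOMe, TiCl4), directed ortho by the titanium phenoxides to C6 and C8, would then give 28 directly.

**Further compounds**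

F1 | step 13 | tert-butyl{[(2R)-2-[2-(benzyloxy)-4,6-dimethoxyphenyl]-4-methylpent-4-en-1-yl]oxy}dimethylsilane | CC(=C)C[C@@H](CO[Si](C)(C)C(C)(C)C)c1c(OCc2ccccc2)cc(OC)cc1OC
F2 | step 13 | 2-[(2R)-1-(tert-butyldimethylsilyloxy)-4-methylpentan-2-yl]-3,5-dimethoxyphenol | CC(C)C[C@@H](CO[Si](C)(C)C(C)(C)C)c1c(O)cc(OC)cc1OC
F3 | step 13 | (1S,4R)-3-(hydroxymethylidene)bicyclo[2.2.1]heptan-2-one | OC=C1[C@@H]2CC[C@@H](C2)C1=O
F4 | step 13 | (1S,4R)-3-diazobicyclo[2.2.1]heptan-2-one | [N-]=[N+]=C1[C@@H]2CC[C@@H](C2)C1=O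
F5 | step 13 | (1S,4R)-3-{2-[(2R)-1-(tert-butyldimethylsilyloxy)-4-methylpentan-2-yl]-3,5-dimethoxyphenoxy}bicyclo[2.2.1]heptan-2-one (C3 epimers) | CC(C)C[C@@H](CO[Si](C)(C)C(C)(C)C)c1c(OC2[C@@H]3CC[C@@H](C3)C2=O)cc(OC)cc1OC
F6 | step 13 | (1S,4R)-3-{2-[(2R)-1-hydroxy-4-methylpentan-2-yl]-3,5-dimethoxyphenoxy}bicyclo[2.2.1]heptan-2-one (C3 epimers) | CC(C)C[C@@H](CO)c1c(OC2[C@@H]3CC[C@@H](C3)C2=O)cc(OC)cc1OC
F7 | step 13 | (1S,4R)-3-{2-[(2R)-1-iodo-4-methylpentan-2-yl]-3,5-dimethoxyphenoxy}bicyclo[2.2.1]heptan-2-one (C3 epimers) | CC(C)C[C@@H](CI)c1c(OC2[C@@H]3CC[C@@H](C3)C2=O)cc(OC)cc1OC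
F8 | step 9 | (2R)-2-[2-(benzyloxy)-4,6-dimethoxyphenyl]-4-methylpent-4-enal | CC(=C)C[C@@H](C=O)c1c(OCc2ccccc2)cc(OC)cc1OC
F9 | step 9 | (1S,3R,4R)-3-exo-{(2R)-2-[2-(benzyloxy)-4,6-dimethoxyphenyl]-1-hydroxy-4-methylpent-4-en-1-yl}bicyclo[2.2.1]heptan-2-one (carbinol epimers) | CC(=C)C[C@@H](C(O)[C@H]1[C@@H]2CC[C@@H](C2)C1=O)c1c(OCc2ccccc2)cc(OC)cc1OC
F10 | step 9 | (1S,4R)-3-{(2S)-2-[2-(benzyloxy)-4,6-dimethoxyphenyl]-4-methylpent-4-en-1-ylidene}bicyclo[2.2.1]heptan-2-one | CC(=C)C[C@@H](C=C1[C@@H]2CC[C@@H](C2)C1=O)c1c(OCc2ccccc2)cc(OC)cc1OC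
F11 | step 18 | (1'R,2R,4S,4'S)-4-isobutyl-3',3'-dimethylspiro[chromane-2,2'-bicyclo[2.2.1]heptane]-5,7-diol | CC(C)C[C@H]1C[C@@]2(Oc3cc(O)cc(O)c31)[C@@H]1CC[C@@H](C1)C2(C)C
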